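**Retrosynthetic overview**

1. Locants used throughout: pyran O1, C2 (quaternary), C3, C4=C5(CH3), C6 (nonenyl); C7 = lactone carbonyl on C2; chain from C2: C8 (CHOH), C9, C10 (C–O of the lactone), C11, C12 (CHOH), C13, C14 (ring-fusion CH on C3).
2. Endgame: target ⇐ C12 ketone 28 (hydride from the convex face) ⇐ β-keto allyl ester 26 (removal of the activating ester on C13).
3. Key disconnection: 26 ⇐ monocyclic dihydropyran 24 by one SmI2 cascade that forms C10–C14 (ketyl–olefin, cyclohexane), C12–C13 (Dieckmann, cyclopentanone) and O–C7 (lactone bridge). Rings form in the order dihydropyran, then cyclohexane, cyclopentane and lactone together.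
4. Enabling feature: the cyclopentane C10–C11–C12–C13–C14 is 1,3-dioxygenated (lactone oxygen on C10, hydroxyl on C12), so C10–C11–C12 is an acetoacetate unit and C13–C14 an alkene (worn as an acrylate) six atoms from the C10 carbonyl. The C7 carboxyl on C2 lies 1,4-cis to the C10 oxygen across the cyclohexane C2–C3–C14–C10–C9–C8, so the alkoxide born in the radical step closes the 2-oxabicyclo[2.2.2]octanone.
5. 24 ⇐ aldehyde 20 + the bis-silyl dienolate of methyl acetoacetate (C8–C12) and a Wittig acrylate at C3; pyran 15 (C2, C3, C6) ⇐ one enantioselective hetero-Diels–Alder reaction of α-keto ester 14 with triene 8, made from (E)-dec-2-enal.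

Key step: step 13

Remark: reagents 16 and 21 are taken as purchased, and the ligand antipodes in steps 7 and 11 are those that the usual chelate models assign to the required series.

**Route**

Step 1
Reactants: 1 (E)-dec-2-enal; 2 2-(triphenylphosphoranylidene)propanal
Product: 3 (2E,4E)-2-methyldodeca-2,4-dienal
Conditions: toluene, 90 °C
Reagents that add atoms: 2-(triphenylphosphoranylidene)propanal, CC(C=O)=P(c1ccccc1)(c1ccccc1)c1ccccc1
Why: Wittig olefination with a stabilised ylide should give the (E)-trisubstituted enal, and the α-branched product is too hindered to be olefinated a second time.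

Step 2
Reactants: 3 (2E,4E)-2-methyldodeca-2,4-dienal; 4 triethyl phosphonoacetate
Product: 5 ethyl (2E,4E,6E)-4-methyltetradeca-2,4,6-trienoate
Conditions: NaH, THF, 0 °C → rt
Reagents that add atoms: triethyl phosphonoacetate, CCOC(=O)CP(=O)(OCC)OCC
Why: Horner–Wadsworth–Emmons olefination of an enal is reliably (E)-selective.

Step 3
Reactants: 5 ethyl (2E,4E,6E)-4-methyltetradeca-2,4,6-trienoate
Product: 6 (2E,4E,6E)-4-methyltetradeca-2,4,6-trien-1-ol
Conditions: iBu2AlH, CH2Cl2, −78 °C
Reagents that add atoms: none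
Why: 1,2-reduction of a conjugated ester by an aluminium hydride gives the allylic alcohol without touching the triene.

Step 4
Reactants: 6 (2E,4E,6E)-4-methyltetradeca-2,4,6-trien-1-ol; 7 chlorotriethylsilane
Product: 8 triethyl{[(2E,4E,6E)-4-methyltetradeca-2,4,6-trien-1-yl]oxy}silane
Conditions: imidazole, CH2Cl2, 0 °C
Reagents that add atoms: chlorotriethylsilane, CC[Si](Cl)(CC)CC
Why: standard silylation; the primary triethylsilyl ether is chosen because step 8 oxidises it directly.

Step 5
Reactants: 9 methyl 2-(hydroxymethyl)acrylate; 10 tert-butylchlorodimethylsilane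
Product: 11 methyl 2-[(tert-butyldimethylsilyloxy)methyl]acrylate
Conditions: imidazole, DMF, rt
Reagents that add atoms: tert-butylchlorodimethylsilane, CC(C)(C)[Si](C)(C)Cl
Why: standard silylation of a primary alcohol.

Step 6
Reactants: 11 methyl 2-[(tert-butyldimethylsilyloxy)methyl]acrylate; 12 ozone
Product: 14 methyl 3-(tert-butyldimethylsilyloxy)-2-oxopropanoate, via ozonide 13 (not isolated)
Conditions: O3, CH2Cl2, −78 °C; then Me2S, −78 °C → rt
Reagents that add atoms: ozone, [O-][O+]=O
Why: ozonolysis of the 1,1-disubstituted alkene with reductive work-up gives the α-keto ester, to be used at once because it hydrates easily.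

Step 7
Reactants: 8 triethyl{[(2E,4E,6E)-4-methyltetradeca-2,4,6-trien-1-yl]oxy}silane; 14 methyl 3-(tert-butyldimethylsilyloxy)-2-oxopropanoate
Product: 15 methyl (2S,3R,6R)-2-[(tert-butyldimethylsilyloxy)methyl]-5-methyl-6-[(E)-non-1-enyl]-3-[(triethylsilyloxy)methyl]-3,6-dihydro-2H-pyran-2-carboxylate
Conditions: Cu(OTf)2 (10 mol%), (R,R)-tBu-BOX (11 mol%), 4 Å molecular sieves, CH2Cl2, −20 °C → rt
Reagents that add atoms: methyl 3-(tert-butyldimethylsilyloxy)-2-oxopropanoate (14), COC(=O)C(=O)CO[Si](C)(C)C(C)(C)C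
Why: Hetero-Diels–Alder reaction of a chelated α-keto ester under divalent-copper bis(oxazoline) catalysis: the ketone carbon should bond to the triene terminus C3 (the only diene unit free of an inside substituent, with pentadienyl-type stabilisation of the developing charge), the endo ester and the (E,E)-geometry place CO2Me, the C3 arm and the C6 chain all cis, and the ligand exposes the Re face of the ketone, which sets C2 (S), C3 (R) and C6 (R).

Step 8
Reactants: 15 the pyran of step 7; 16 allyl (triphenylphosphoranylidene)acetate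
Product: 18 methyl (2S,3S,6R)-3-[(E)-3-(allyloxy)-3-oxoprop-1-enyl]-2-[(tert-butyldimethylsilyloxy)methyl]-5-methyl-6-[(E)-non-1-enyl]-3,6-dihydro-2H-pyran-2-carboxylate, via aldehyde 17 (not isolated)
Conditions: (COCl)2, DMSO, CH2Cl2, −78 → −40 °C; Et3N, −78 °C; then 16, −78 °C → rt
Reagents that add atoms: allyl (triphenylphosphoranylidene)acetate, C=CCOC(=O)C=P(c1ccccc1)(c1ccccc1)c1ccccc1
Why: Swern conditions oxidise a primary triethylsilyl ether directly to the aldehyde, so the free γ-hydroxy ester (which would lactonise onto the cis C7 ester) never forms, and the in-situ Wittig reaction with the stabilised ylide gives the (E)-acrylate before the β-alkoxy, β,γ-unsaturated aldehyde can epimerise or eliminate.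

Step 9
Reactants: 18 the acrylate of step 8
Product: 19 methyl (2S,3S,6R)-3-[(E)-3-(allyloxy)-3-oxoprop-1-enyl]-2-(hydroxymethyl)-5-methyl-6-[(E)-non-1-enyl]-3,6-dihydro-2H-pyran-2-carboxylate
Conditions: HF·pyridine, pyridine, THF, 0 °C → rt
Reagents that add atoms: none
Why: buffered, non-basic fluoride desilylation removes the primary TBS ether while sparing the acrylate, whose γ-hydrogen at C3 and whose β-carbon (oxa-Michael) would be at risk with basic fluoride.

Step 10
Reactants: 19 the alcohol of step 9
Product: 20 methyl (2S,3S,6R)-3-[(E)-3-(allyloxy)-3-oxoprop-1-enyl]-2-formyl-5-methyl-6-[(E)-non-1-enyl]-3,6-dihydro-2H-pyran-2-carboxylate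
Conditions: Dess–Martin periodinane, NaHCO3, CH2Cl2, 0 °C → rt
Reagents that add atoms: none
Why: Dess–Martin oxidation of a neopentyl primary alcohol gives a non-enolisable α-alkoxy-α-formyl ester.

Step 11
Reactants: 20 the aldehyde of step 10; 21 1-methoxy-1,3-bis(trimethylsilyloxy)buta-1,3-diene
Product: 23 methyl (2S,3S,6R)-3-[(E)-3-(allyloxy)-3-oxoprop-1-enyl]-2-[(1R)-1-hydroxy-5-methoxy-3,5-dioxopentyl]-5-methyl-6-[(E)-non-1-enyl]-3,6-dihydro-2H-pyran-2-carboxylate, via silyl aldol adduct 22 (not isolated)
Conditions: Ti(OiPr)4 (20 mol%), (R)-BINOL (20 mol%), 4 Å molecular sieves, THF, −78 → −20 °C; then aq. citric acid, THF, 0 °C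
Reagents that add atoms: 1-methoxy-1,3-bis(trimethylsilyloxy)buta-1,3-diene, C=C(O[Si](C)(C)C)C=C(OC)O[Si](C)(C)C
Why: Vinylogous Mukaiyama aldol addition at the Re face of the aldehyde, the face favoured both by the formyl–ester chelate (attack past ring O1 and not past C3) and by the polar Felkin–Anh model and reinforced by the matched titanium BINOLate, should set C8 (R); mild acid then removes both silyl groups.

Step 12
Reactants: 23 the δ-hydroxy-β-keto ester of step 11; 7 chlorotriethylsilane
Product: 24 methyl (2S,3S,6R)-3-[(E)-3-(allyloxy)-3-oxoprop-1-enyl]-2-[(1R)-5-methoxy-3,5-dioxo-1-(triethylsilyloxy)pentyl]-5-methyl-6-[(E)-non-1-enyl]-3,6-dihydro-2H-pyran-2-carboxylate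
Conditions: imidazole, DMAP (cat.), DMF, 0 °C → rt
Reagents that add atoms: chlorotriethylsilane, CC[Si](Cl)(CC)CC
Why: silylation removes the only hydroxyl proton so that the cascade can run aprotic, under conditions too mild to lactonise the δ-hydroxy-β-keto ester.

Step 13
Reactants: 24 the β-keto ester/acrylate of step 12
Product: 26 tetracyclic β-keto allyl ester lactone (target skeleton; C12 ketone; allyl ester on C13; C8–OTES), via hydroxy diester 25 (not isolated)
Conditions: SmI2 (2.5 equiv), HMPA (10 equiv), THF, −78 °C (24 added slowly) → rt; aq. NH4Cl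
Reagents that add atoms: none
Why: Single-electron reduction of the samarium-chelated C10 ketone gives a ketyl that adds 6-exo-trig to the acrylate β-carbon C14 (closing the cyclohexane), the second electron turns the α-ester radical into a trivalent-samarium enolate at C13 that acylates the C12 methyl ester 5-exo-trig (Dieckmann, closing the cyclopentanone), and the C10 samarium alkoxide closes the δ-lactone on the C7 methyl ester (bridging the 2-oxabicyclo[2.2.2]octanone). The closest known reaction type is the SmI2 ketyl–olefin radical cyclisation terminated by anionic trapping of the samarium enolate (radical–polar crossover sequences ending in aldol or Claisen acylation), together with the Claisen condensation of samarium ester enolates. The cyclohexane should close through a chair in which the trans-disposed C2 and C3 arms are both equatorial on the pyran half-chair, so the acrylate lies equatorial and C14–H ends anti to C3–H; the cyclopentanone can only close cis-fused, and the lactone only from the isomer with the C10 oxygen cis to C7. C10 is controlled by the usual anti course of ketyl–olefin additions: the bulky HMPA-ligated O–Sm group stays equatorial and trans to C13, which is the isomer whose alkoxide faces the axial C7 ester. The step needs the ketone to be reduced before the esters (β-keto ester chelation secures this), the enolate to meet the C12 ester and not C7 (an equatorial C13 cannot reach the axial C7 ester), and no proton source (C8–OH is silylated and 24 is added slowly to excess SmI2 so that the acidic β-keto ester cannot quench the enolate). The product leaves the flask as a stabilised β-keto ester enolate, which should protect the new ketone from over-reduction and from β-elimination of the lactone oxygen.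

Step 14
Reactants: 26 the β-keto allyl ester lactone of step 13
Product: 28 tetracyclic keto lactone (target skeleton; C12 ketone; C8–OTES), via β-keto acid 27 (not isolated)
Conditions: Pd(PPh3)4 (5 mol%), morpholine, THF, rt
Reagents that add atoms: none
Why: zerovalent palladium ionises the allyl ester (morpholine traps the allyl group) and the β-keto acid loses CO2 at room temperature through the C12–C13 enol, so the base-sensitive β-acyloxy ketone never passes through its C11 enolate.

Step 15
Reactants: 28 the keto lactone of step 14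
Product: 29 C8 triethylsilyl ether of the target
Conditions: NaBH4, MeOH/CH2Cl2, −78 → −40 °C
Reagents that add atoms: none
Why: borohydride reduction from the convex face of the cyclopentanone (the face of the lactone oxygen and C14–H; the concave face is screened by the C9 methylene of the bicyclo[2.2.2]octane) should set C12 (R) with the hydroxyl trans to the lactone oxygen, and the low temperature avoids β-elimination.

Step 16
Reactants: 29 the silyl ether of step 15
Product: 30 CNP0127096.2
Conditions: HF·pyridine, pyridine, THF, 0 °C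
Reagents that add atoms: none
Why: buffered fluoride desilylation frees the C8 hydroxyl without opening the lactone or ionising the doubly allylic C6–O1 ether.

**Compound list**

1 | (E)-dec-2-enal | CCCCCCC/C=C/C=O | starting material
2 | 2-(triphenylphosphoranylidene)propanal | CC(C=O)=P(c1ccccc1)(c1ccccc1)c1ccccc1 | starting material
3 | (2E,4E)-2-methyldodeca-2,4-dienal | CCCCCCC/C=C/C=C(\C)C=O | intermediate
4 | triethyl phosphonoacetate | CCOC(=O)CP(=O)(OCC)OCC | starting material
5 | ethyl (2E,4E,6E)-4-methyltetradeca-2,4,6-trienoate | CCCCCCC/C=C/C=C(\C)/C=C/C(=O)OCC | intermediate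
6 | (2E,4E,6E)-4-methyltetradeca-2,4,6-trien-1-ol | CCCCCCC/C=C/C=C(\C)/C=C/CO | intermediate
7 | chlorotriethylsilane | CC[Si](Cl)(CC)CC | starting material
8 | triethyl{[(2E,4E,6E)-4-methyltetradeca-2,4,6-trien-1-yl]oxy}silane | CCCCCCC/C=C/C=C(\C)/C=C/CO[Si](CC)(CC)CC | intermediate
9 | methyl 2-(hydroxymethyl)acrylate | C=C(CO)C(=O)OC | starting material
10 | tert-butylchlorodimethylsilane | CC(C)(C)[Si](C)(C)Cl | starting material
11 | methyl 2-[(tert-butyldimethylsilyloxy)methyl]acrylate | C=C(CO[Si](C)(C)C(C)(C)C)C(=O)OC | intermediate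
12 | ozone | [O-][O+]=O | starting material
13 | methyl 3-[(tert-butyldimethylsilyloxy)methyl]-1,2,4-trioxolane-3-carboxylate (ozonide of 11) | COC(=O)C1(CO[Si](C)(C)C(C)(C)C)OCOO1 | intermediate
14 | methyl 3-(tert-butyldimethylsilyloxy)-2-oxopropanoate | COC(=O)C(=O)CO[Si](C)(C)C(C)(C)C | intermediate
15 | methyl (2S,3R,6R)-2-[(tert-butyldimethylsilyloxy)methyl]-5-methyl-6-[(E)-non-1-enyl]-3-[(triethylsilyloxy)methyl]-3,6-dihydro-2H-pyran-2-carboxylate (CO2Me, C3 arm and C6 chain all cis) | CCCCCCC/C=C/[C@H]1O[C@](C(=O)OC)(CO[Si](C)(C)C(C)(C)C)[C@@H](CO[Si](CC)(CC)CC)C=C1C | intermediate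
16 | allyl (triphenylphosphoranylidene)acetate | C=CCOC(=O)C=P(c1ccccc1)(c1ccccc1)c1ccccc1 | starting material
17 | methyl (2S,3S,6R)-2-[(tert-butyldimethylsilyloxy)methyl]-3-formyl-5-methyl-6-[(E)-non-1-enyl]-3,6-dihydro-2H-pyran-2-carboxylate | CCCCCCC/C=C/[C@H]1O[C@](C(=O)OC)(CO[Si](C)(C)C(C)(C)C)[C@@H](C=O)C=C1C | intermediate
18 | methyl (2S,3S,6R)-3-[(E)-3-(allyloxy)-3-oxoprop-1-enyl]-2-[(tert-butyldimethylsilyloxy)methyl]-5-methyl-6-[(E)-non-1-enyl]-3,6-dihydro-2H-pyran-2-carboxylate | CCCCCCC/C=C/[C@H]1O[C@](C(=O)OC)(CO[Si](C)(C)C(C)(C)C)[C@@H](/C=C/C(=O)OCC=C)C=C1C | intermediate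
19 | methyl (2S,3S,6R)-3-[(E)-3-(allyloxy)-3-oxoprop-1-enyl]-2-(hydroxymethyl)-5-methyl-6-[(E)-non-1-enyl]-3,6-dihydro-2H-pyran-2-carboxylate | CCCCCCC/C=C/[C@H]1O[C@](C(=O)OC)(CO)[C@@H](/C=C/C(=O)OCC=C)C=C1C | intermediate
20 | methyl (2S,3S,6R)-3-[(E)-3-(allyloxy)-3-oxoprop-1-enyl]-2-formyl-5-methyl-6-[(E)-non-1-enyl]-3,6-dihydro-2H-pyran-2-carboxylate | CCCCCCC/C=C/[C@H]1O[C@](C(=O)OC)(C=O)[C@@H](/C=C/C(=O)OCC=C)C=C1C | intermediate
21 | 1-methoxy-1,3-bis(trimethylsilyloxy)buta-1,3-diene | C=C(O[Si](C)(C)C)C=C(OC)O[Si](C)(C)C | starting material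
22 | bis-silyl aldol adduct of 20 (C8–OSiMe3; C10 as trimethylsilyl enol ether of the β-keto ester) | CCCCCCC/C=C/[C@H]1O[C@](C(=O)OC)([C@H](O[Si](C)(C)C)CC(O[Si](C)(C)C)=CC(=O)OC)[C@@H](/C=C/C(=O)OCC=C)C=C1C | intermediate
23 | methyl (2S,3S,6R)-3-[(E)-3-(allyloxy)-3-oxoprop-1-enyl]-2-[(1R)-1-hydroxy-5-methoxy-3,5-dioxopentyl]-5-methyl-6-[(E)-non-1-enyl]-3,6-dihydro-2H-pyran-2-carboxylate | CCCCCCC/C=C/[C@H]1O[C@](C(=O)OC)([C@H](O)CC(=O)CC(=O)OC)[C@@H](/C=C/C(=O)OCC=C)C=C1C | intermediate
24 | methyl (2S,3S,6R)-3-[(E)-3-(allyloxy)-3-oxoprop-1-enyl]-2-[(1R)-5-methoxy-3,5-dioxo-1-(triethylsilyloxy)pentyl]-5-methyl-6-[(E)-non-1-enyl]-3,6-dihydro-2H-pyran-2-carboxylate | CCCCCCC/C=C/[C@H]1O[C@](C(=O)OC)([C@H](O[Si](CC)(CC)CC)CC(=O)CC(=O)OC)[C@@H](/C=C/C(=O)OCC=C)C=C1C | intermediate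
25 | tricyclic hydroxy diester before lactonisation: pyran trans-fused to the cyclohexane, C10–OH cis to the C7 methyl ester, cis-fused 2-(allyloxycarbonyl)cyclopentanone, C8–OTES; C2, C3, C6, C8, C10, C14 as in the target, C13 unassigned | CCCCCCC/C=C/[C@H]1O[C@]2(C(=O)OC)[C@H](O[Si](CC)(CC)CC)C[C@](O)(CC(=O)C3C(=O)OCC=C)[C@H]3[C@H]2C=C1C | intermediate
26 | tetracyclic β-keto allyl ester lactone: target skeleton with C12 ketone, allyl ester on C13 (epimers/enol), C8–OTES; other stereocentres as in the target | CCCCCCC/C=C/[C@H]1O[C@@]23C(=O)O[C@]4(CC(=O)C(C(=O)OCC=C)[C@@H]4[C@H]2C=C1C)C[C@H]3O[Si](CC)(CC)CC | intermediate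
27 | β-keto acid from 26 (CO2H on C13) | CCCCCCC/C=C/[C@H]1O[C@@]23C(=O)O[C@]4(CC(=O)C(C(=O)O)[C@@H]4[C@H]2C=C1C)C[C@H]3O[Si](CC)(CC)CC | intermediate
28 | tetracyclic keto lactone: target skeleton with C12 ketone, C8–OTES; stereocentres as in the target | CCCCCCC/C=C/[C@H]1O[C@@]23C(=O)O[C@]4(CC(=O)C[C@@H]4[C@H]2C=C1C)C[C@H]3O[Si](CC)(CC)CC | intermediate
29 | C8 triethylsilyl ether of the target (C12 R) | CCCCCCC/C=C/[C@H]1O[C@@]23C(=O)O[C@]4(C[C@H](O)C[C@@H]4[C@H]2C=C1C)C[C@H]3O[Si](CC)(CC)CC | intermediate
30 | CNP0127096.2 (C2 S, C3 R, C6 R, C8 R, C10 R, C12 R, C14 R in the locants above) | CCCCCCC/C=C/[C@H]1O[C@@]23C(=O)O[C@]4(C[C@H](O)C[C@@H]4[C@H]2C=C1C)C[C@H]3O | target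

**Step count and risks**

Total step count: 16. Longest linear sequence: 14 (steps 1–4 and 7–16; steps 5 and 6 form the side branch).

Steps most likely to fail:

Step 13. The cascade may stall after the first ring if the samarium enolate is protonated by the acidic β-keto ester before it acylates. It may also close C10 with poor facial selectivity, because the required chair places C11 1,3-diaxial to the C8 silyloxy group; the wrong isomer leaves an alkoxide that cannot lactonise. The fallback forms the same two carbon–carbon bonds by a Pauson–Khand reaction and adds the C10 oxygen afterwards, anti to that same axial silyloxy group. It sets out from 15 and returns at 28. Silyl ether 15 is oxidised as in step 8 and the aldehyde is methylenated in the same flask (Ph3P=CH2 from Ph3PCH3Br and KN(SiMe3)2, THF, −78 °C) to the 3-vinyl pyran F1. HF·pyridine gives the primary alcohol F2 and Dess–Martin oxidation the aldehyde F3. Barbier propargylation (propargyl bromide, Zn, THF) under the same chelate control as step 11 should give the homopropargylic alcohol F4, which is silylated (chlorotriethylsilane, imidazole) to the enyne F5. The Pauson–Khand reaction (Co2(CO)8, CH2Cl2; then N-methylmorpholine N-oxide) joins C10 to C14 and C13 to C12, with carbon monoxide as C12, through a chair with the vinyl group equatorial, to give the tricyclic enone F6. Copper-catalysed conjugate borylation (CuCl, NaOtBu, 1,2-bis(diphenylphosphino)benzene, B2pin2, MeOH, THF) gives the β-boryl ketone F7, and oxidation (NaBO3, THF/H2O) gives the β-hydroxy ketone F8. Neutral lactonisation (Bu2SnO cat., toluene, 80 °C) then gives 28.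

Step 7. The ketone dienophile may be too unreactive toward the unactivated triene, a carbonyl-ene reaction at the C5 methyl group may compete, or endo and facial control may be insufficient at a ketone. The fallback uses an aldehyde dienophile and builds the quaternary centre afterwards. It sets out from 8 and returns at 15. Triene 8 and methyl glyoxylate under the same divalent-copper bis(oxazoline) catalysis should give the 2-monosubstituted pyran ester F9, whose C2 epimers both serve. Enolisation (LiN(iPr)2, THF, −78 °C) and trapping with monomeric formaldehyde, anti to the cis C3 and C6 substituents, gives the hydroxymethyl ester F10. Silylation (tert-butylchlorodimethylsilane, imidazole) gives 15.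

Step 11. Facial selectivity at the hindered α-quaternary aldehyde may be poor if the five-membered chelate through ring O1 competes with the formyl–ester chelate. The fallback is auxiliary-controlled. It sets out from 20 and returns at 24. The titanium enolate of N-acetyl-4-benzylthiazolidine-2-thione (TiCl4, iPr2NEt, CH2Cl2, −78 °C; auxiliary antipode chosen for the (R)-carbinol, drawn here as S) gives the acetate aldol adduct F11. Silylation (chlorotriethylsilane, imidazole) gives the silyl ether F12. Displacement of the auxiliary with the magnesium salt of monomethyl malonate (KO2CCH2CO2Me, MgCl2, imidazole, THF, rt) and loss of CO2 gives 24.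

Further compounds

F1 | step 13 | methyl 2-[(tert-butyldimethylsilyloxy)methyl]-5-methyl-6-[(E)-non-1-enyl]-3-vinyl-3,6-dihydro-2H-pyran-2-carboxylate (ring stereocentres as in 18) | CCCCCCC/C=C/[C@H]1O[C@](C(=O)OC)(CO[Si](C)(C)C(C)(C)C)[C@@H](C=C)C=C1C
F2 | step 13 | methyl 2-(hydroxymethyl)-5-methyl-6-[(E)-non-1-enyl]-3-vinyl-3,6-dihydro-2H-pyran-2-carboxylate | CCCCCCC/C=C/[C@H]1O[C@](C(=O)OC)(CO)[C@@H](C=C)C=C1C
F3 | step 13 | methyl 2-formyl-5-methyl-6-[(E)-non-1-enyl]-3-vinyl-3,6-dihydro-2H-pyran-2-carboxylate | CCCCCCC/C=C/[C@H]1O[C@](C(=O)OC)(C=O)[C@@H](C=C)C=C1C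
F4 | step 13 | methyl 2-[(1R)-1-hydroxybut-3-ynyl]-5-methyl-6-[(E)-non-1-enyl]-3-vinyl-3,6-dihydro-2H-pyran-2-carboxylate | CCCCCCC/C=C/[C@H]1O[C@](C(=O)OC)([C@H](O)CC#C)[C@@H](C=C)C=C1C
F5 | step 13 | methyl 5-methyl-6-[(E)-non-1-enyl]-2-[(1R)-1-(triethylsilyloxy)but-3-ynyl]-3-vinyl-3,6-dihydro-2H-pyran-2-carboxylate | CCCCCCC/C=C/[C@H]1O[C@](C(=O)OC)([C@H](O[Si](CC)(CC)CC)CC#C)[C@@H](C=C)C=C1C
F6 | step 13 | tricyclic enone (C10=C11, C12 ketone, C7 methyl ester, C8–OTES, C14 as in the target) | CCCCCCC/C=C/[C@H]1O[C@]2(C(=O)OC)[C@H](O[Si](CC)(CC)CC)CC3=CC(=O)C[C@@H]3[C@H]2C=C1C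
F7 | step 13 | β-boryl ketone (pinacolboryl on C10, cis to the C7 ester) | CCCCCCC/C=C/[C@H]1O[C@]2(C(=O)OC)[C@H](O[Si](CC)(CC)CC)C[C@](B4OC(C)(C)C(C)(C)O4)(CC(=O)C3)[C@H]3[C@H]2C=C1C
F8 | step 13 | β-hydroxy ketone (C10–OH cis to the C7 ester, C12 ketone) | CCCCCCC/C=C/[C@H]1O[C@]2(C(=O)OC)[C@H](O[Si](CC)(CC)CC)C[C@](O)(CC(=O)C3)[C@H]3[C@H]2C=C1C
F9 | step 7 | methyl (3R,6R)-5-methyl-6-[(E)-non-1-enyl]-3-[(triethylsilyloxy)methyl]-3,6-dihydro-2H-pyran-2-carboxylate (2,3-cis isomer drawn) | CCCCCCC/C=C/[C@H]1O[C@@H](C(=O)OC)[C@@H](CO[Si](CC)(CC)CC)C=C1C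
F10 | step 7 | methyl (2S,3R,6R)-2-(hydroxymethyl)-5-methyl-6-[(E)-non-1-enyl]-3-[(triethylsilyloxy)methyl]-3,6-dihydro-2H-pyran-2-carboxylate | CCCCCCC/C=C/[C@H]1O[C@](C(=O)OC)(CO)[C@@H](CO[Si](CC)(CC)CC)C=C1C
F11 | step 11 | acetate aldol adduct of 20: N-[(3R)-3-hydroxy-3-(pyran-2-yl)propanoyl]-(4S)-4-benzylthiazolidine-2-thione | CCCCCCC/C=C/[C@H]1O[C@](C(=O)OC)([C@H](O)CC(=O)N2C(=S)SC[C@@H]2Cc2ccccc2)[C@@H](/C=C/C(=O)OCC=C)C=C1C
F12 | step 11 | triethylsilyl ether of F11 | CCCCCCC/C=C/[C@H]1O[C@](C(=O)OC)([C@H](O[Si](CC)(CC)CC)CC(=O)N2C(=S)SC[C@@H]2Cc2ccccc2)[C@@H](/C=C/C(=O)OCC=C)C=C1C
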